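The route rests on disconnecting the benzene ring (ring A) of the phthalide at C3a–C4 and C7–C7a. One Diels–Alder/aromatisation operation builds that ring from an acyclic 2-alkoxy ketene-acetal diene and an alkynyl aldehyde ester. The three neighbouring oxygens on C4 (free OH), C5 (sesquiterpenyl ether) and C6 (OMe), and the two carbon substituents on C3a and C7a that become lactone ring B, thus arrive already differentiated, and no arene has to be functionalised selectively. The diene precursor is a 1,3-dimethoxy-1-trimethylsilyloxybutadiene carrying the hydrated farnesyl chain as its C2 ether, with the tertiary alcohol masked as a trimethylsilyl ether that is installed before the carbenoid etherification.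

Key step: step 10

Remarks: atom numbers C1–C7a are those of the phthalide ring system of the target. "TMS-chain" stands for the (2E,6E)-3,7,11-trimethyl-11-(trimethylsilyloxy)dodeca-2,6-dien-1-yl group and "HO-chain" for the (2E,6E)-11-hydroxy-3,7,11-trimethyldodeca-2,6-dien-1-yl group.
Assumption: 3, 4, 10 and 15 are racemic at centres that are all removed again, and 11 and 12 are drawn as one double-bond isomer each, the other isomer being expected to react in the same way.

Step 1
Reactants: 1 (2E,6E)-farnesol
Product: 2 (2E,6E)-farnesyl acetate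
Conditions: Ac2O, pyridine, DMAP (cat.), 0 °C to rt
Reagents that add atoms: acetic anhydride, CC(=O)OC(C)=O
Why: O-Acetylation of a primary allylic alcohol is routine, leaves both alkene geometries untouched, and the acetate deactivates the C2=C3 alkene towards the electrophile of step 2.

Step 2
Reactants: 2 (2E,6E)-farnesyl acetate
Product: 3 (2E,6E)-10-bromo-11-hydroxy-3,7,11-trimethyldodeca-2,6-dien-1-yl acetate (racemic at C10)
Conditions: NBS (1.05 equiv), THF/H2O (3:1), 0 °C
Reagents that add atoms: N-bromosuccinimide, O=C1CCC(=O)N1Br; water, O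
Why: Bromohydrin formation should take place at the terminal trisubstituted alkene, the most exposed and most electron-rich one of the polyprenyl chain in aqueous THF, with water opening the bromonium ion at the tertiary carbon C11 (Markovnikov), and the new C10 stereocentre is formed racemic and removed in step 3.

Step 3
Reactants: 3 (2E,6E)-10-bromo-11-hydroxy-3,7,11-trimethyldodeca-2,6-dien-1-yl acetate
Product: 5 (2E,6E)-3,7,11-trimethyldodeca-2,6-diene-1,11-diol, via 10,11-epoxyfarnesol alkoxide 4 (not isolated)
Conditions: LiAlH4 (3 equiv), THF, 0 °C to reflux; then H2O, 15% aq. NaOH, H2O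
Reagents that add atoms: none
Why: In this hydride reduction of a halohydrin, LiAlH4 cleaves the acetate, the tertiary alkoxide displaces bromide to give the epoxide, and hydride opens the trisubstituted epoxide by SN2 attack at the less hindered C10, which leaves the tertiary alcohol on C11 and erases the C10 stereocentre.

Step 4
Reactants: 5 (2E,6E)-3,7,11-trimethyldodeca-2,6-diene-1,11-diol
Product: 7 (2E,6E)-3,7,11-trimethyl-11-(trimethylsilyloxy)dodeca-2,6-dien-1-ol, via bis(trimethylsilyl) ether 6 (not isolated)
Conditions: 1-(trimethylsilyl)imidazole (2.5 equiv), CH2Cl2, rt; then MeOH, K2CO3 (0.1 equiv), 0 °C, short time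
Reagents that add atoms: 1-(trimethylsilyl)imidazole, C[Si](C)(C)n1ccnc1
Why: Exhaustive silylation followed by selective methanolysis exploits the large rate difference between an unhindered primary allylic trimethylsilyl ether and a tertiary one, so that the carbenoid of step 6 is offered a single O–H bond and the enolate chemistry of steps 7 and 8 meets no second acidic site.

Step 5
Reactants: 8 methyl acetoacetate
Product: 9 methyl 2-diazo-3-oxobutanoate
Conditions: 4-acetamidobenzenesulfonyl azide, Et3N, MeCN, 0 °C to rt
Reagents that add atoms: 4-acetamidobenzenesulfonyl azide, CC(=O)Nc1ccc(cc1)S(=O)(=O)N=[N+]=[N-]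
Why: Regitz diazo transfer from a sulfonyl azide to the active methylene group of a β-keto ester under amine base is a standard and reliable reaction.

Step 6
Reactants: 7 (2E,6E)-3,7,11-trimethyl-11-(trimethylsilyloxy)dodeca-2,6-dien-1-ol; 9 methyl 2-diazo-3-oxobutanoate
Product: 10 methyl 3-oxo-2-(TMS-chain-oxy)butanoate (racemic, keto/enol mixture)
Conditions: Rh2(OAc)4 (1 mol%), CH2Cl2, rt, slow addition of 9; product carried on without delay
Reagents that add atoms: none
Why: In this rhodium-carbenoid O–H insertion the electrophilic acceptor/acceptor carbenoid from 9 should be captured by the only free hydroxyl group much faster than it cyclopropanates trisubstituted alkenes, at room temperature the enol first formed should tautomerise and not rearrange, and the new α-stereocentre is racemic and becomes sp2 in step 7.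

Step 7
Reactants: 10 methyl 3-oxo-2-(TMS-chain-oxy)butanoate
Product: 11 methyl (2Z)-3-methoxy-2-(TMS-chain-oxy)but-2-enoate
Conditions: KN(SiMe3)2 (commercial solution, 1.05 equiv), THF/DMPU, −78 °C; MeOTf (1.1 equiv), −78 to 0 °C
Reagents that add atoms: methyl trifluoromethanesulfonate, COS(=O)(=O)C(F)(F)F
Why: In this O-alkylation of a β-keto ester enolate the dissociated potassium enolate should react with the hard electrophile at oxygen, since C-methylation would create a fully substituted α-alkoxy carbon, and the low temperature keeps the allyloxy enolate from sigmatropic rearrangement.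

Step 8
Reactants: 11 methyl (2Z)-3-methoxy-2-(TMS-chain-oxy)but-2-enoate
Product: 12 (1E)-1,3-dimethoxy-2-(TMS-chain-oxy)-1-(trimethylsilyloxy)buta-1,3-diene
Conditions: Me3SiCl (1.5 equiv), then LiN(iPr)2 (commercial solution, 1.15 equiv), THF, −78 to 0 °C (in situ trapping); volatiles removed in vacuo, pentane, filtration under argon, used crude
Reagents that add atoms: chlorotrimethylsilane, C[Si](C)(C)Cl
Why: Kinetic γ-deprotonation of a β-methoxy enoate to the extended lithium dienolate and silylation on the ester oxygen is the standard preparation of 1-alkoxy-1-silyloxy-1,3-dienes, and trapping in situ at −78 °C leaves the dienolate no time for Wittig-type rearrangement of its allyl ether.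

Step 9
Reactants: 13 methyl 4-hydroxybut-2-ynoate
Product: 14 methyl 4-oxobut-2-ynoate
Conditions: activated MnO2 (10 equiv), CH2Cl2, rt; filtration through Celite, solution used at once
Reagents that add atoms: none
Why: Activated MnO2 oxidises propargylic alcohols selectively to ynals without over-oxidation, and filtration alone gives a solution of the sensitive aldehyde that need not be concentrated.

Step 10
Reactants: 12 (1E)-1,3-dimethoxy-2-(TMS-chain-oxy)-1-(trimethylsilyloxy)buta-1,3-diene; 14 methyl 4-oxobut-2-ynoate
Product: 16 methyl 2-formyl-3-hydroxy-4-(HO-chain-oxy)-5-methoxybenzoate, via cyclohexadiene cycloadduct 15 (not isolated)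
Conditions: 14 (1.3 equiv), CH2Cl2, −78 to 0 °C, no Lewis acid; then 0.5 M aq. HCl, THF, 0 °C to rt
Reagents that add atoms: none
Why: The vinylogous ketene acetal 12 and the doubly activated alkyne 14 should combine in a concerted but strongly asynchronous normal-demand [4+2] cycloaddition, in which the CH2 terminus of the diene (largest HOMO coefficient) bonds first to the ester-bearing alkyne carbon (C7–C7a) and the ketene-acetal carbon then bonds to the formyl-bearing carbon (C3a–C4), giving cyclohexa-1,4-diene 15. The closest known reaction type is the Diels–Alder benzannulation of 1-alkoxy-1-silyloxy-1,3-dienes with acetylenic esters, ketones and aldehydes followed by loss of alcohol. The six-membered carbocycle, ring A of the phthalide, is closed by the intermolecular cycloaddition itself, both ring bonds being made suprafacially across the s-cis diene and not by cyclisation of a tethered chain. The only stereocentre formed, the mixed methyl silyl ketal carbon of 15, needs no control because dilute acid collapses this ketal with loss of methanol, aromatises the ring and removes both trimethylsilyl groups, so that the former ester oxygen becomes the C4 phenol, the C2 ether the C5 ether and the enol ether the C6 methoxy group. The step needs regioselectivity and chemoselectivity: the formyl group is the stronger acceptor, so the alkyne carbon β to it (the one carrying CO2Me) is the most electrophilic site and should take the nucleophilic CH2 terminus, which places CHO beside the new phenol, and the triple bond, activated from both ends, should react faster than the aldehyde carbonyl as long as no Lewis acid is present. Working at or below 0 °C also keeps the allyl vinyl ether unit of 12 far from the temperature of a Claisen rearrangement.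

Step 11
Reactants: 16 methyl 2-formyl-3-hydroxy-4-(HO-chain-oxy)-5-methoxybenzoate
Product: 18 Farnesylemefuranone E, via hydroxymethyl benzoate 17 (not isolated)
Conditions: NaBH4 (1.0 equiv), MeOH/THF, 0 °C; then 1 M aq. HCl to pH 3, rt
Reagents that add atoms: none
Why: Chemoselective NaBH4 reduction of the aldehyde beside a methyl ester should give the benzylic alcohol, which closes the five-membered lactone (ring B) by 5-exo-trig acyl substitution on the neighbouring ester with loss of methanol, and no stereocentre is involved.

Compound list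
1 | (2E,6E)-farnesol | CC(C)=CCC/C(C)=C/CC/C(C)=C/CO | starting material
2 | (2E,6E)-farnesyl acetate | CC(C)=CCC/C(C)=C/CC/C(C)=C/COC(C)=O | intermediate
3 | (2E,6E)-10-bromo-11-hydroxy-3,7,11-trimethyldodeca-2,6-dien-1-yl acetate, racemic | CC(C)(O)C(Br)CC/C(C)=C/CC/C(C)=C/COC(C)=O | intermediate
4 | (2E,6E)-10,11-epoxy-3,7,11-trimethyldodeca-2,6-dien-1-ol (10,11-epoxyfarnesol), racemic, present as its alkoxide, not isolated | CC1(C)OC1CC/C(C)=C/CC/C(C)=C/CO | intermediate
5 | (2E,6E)-3,7,11-trimethyldodeca-2,6-diene-1,11-diol | CC(C)(O)CCC/C(C)=C/CC/C(C)=C/CO | intermediate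
6 | (2E,6E)-3,7,11-trimethyl-1,11-bis(trimethylsilyloxy)dodeca-2,6-diene, not isolated | C[Si](C)(C)OC(C)(C)CCC/C(C)=C/CC/C(C)=C/CO[Si](C)(C)C | intermediate
7 | (2E,6E)-3,7,11-trimethyl-11-(trimethylsilyloxy)dodeca-2,6-dien-1-ol | C[Si](C)(C)OC(C)(C)CCC/C(C)=C/CC/C(C)=C/CO | intermediate
8 | methyl acetoacetate | COC(=O)CC(C)=O | starting material
9 | methyl 2-diazo-3-oxobutanoate | COC(=O)C(=[N+]=[N-])C(C)=O | intermediate
10 | methyl 3-oxo-2-(TMS-chain-oxy)butanoate, racemic | COC(=O)C(OC/C=C(\C)CC/C=C(\C)CCCC(C)(C)O[Si](C)(C)C)C(C)=O | intermediate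
11 | methyl (2Z)-3-methoxy-2-(TMS-chain-oxy)but-2-enoate (drawn isomer, geometry of this bond immaterial) | COC(=O)/C(OC/C=C(\C)CC/C=C(\C)CCCC(C)(C)O[Si](C)(C)C)=C(\C)OC | intermediate
12 | (1E)-1,3-dimethoxy-2-(TMS-chain-oxy)-1-(trimethylsilyloxy)buta-1,3-diene (drawn isomer, ketene-acetal geometry immaterial) | C=C(OC)/C(OC/C=C(\C)CC/C=C(\C)CCCC(C)(C)O[Si](C)(C)C)=C(/OC)O[Si](C)(C)C | intermediate
13 | methyl 4-hydroxybut-2-ynoate | COC(=O)C#CCO | starting material
14 | methyl 4-oxobut-2-ynoate | COC(=O)C#CC=O | intermediate
15 | methyl 2-formyl-3,5-dimethoxy-4-(TMS-chain-oxy)-3-(trimethylsilyloxy)cyclohexa-1,4-diene-1-carboxylate, racemic, not isolated | COC(=O)C1=C(C=O)C(OC)(O[Si](C)(C)C)C(OC/C=C(\C)CC/C=C(\C)CCCC(C)(C)O[Si](C)(C)C)=C(OC)C1 | intermediate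
16 | methyl 2-formyl-3-hydroxy-4-(HO-chain-oxy)-5-methoxybenzoate | COC(=O)c1cc(OC)c(OC/C=C(\C)CC/C=C(\C)CCCC(C)(C)O)c(O)c1C=O | intermediate
17 | methyl 3-hydroxy-2-(hydroxymethyl)-4-(HO-chain-oxy)-5-methoxybenzoate, not isolated | COC(=O)c1cc(OC)c(OC/C=C(\C)CC/C=C(\C)CCCC(C)(C)O)c(O)c1CO | intermediate
18 | Farnesylemefuranone E, 4-hydroxy-5-(HO-chain-oxy)-6-methoxy-2-benzofuran-1(3H)-one | COc1cc2c(c(O)c1OC/C=C(\C)CC/C=C(\C)CCCC(C)(C)O)COC2=O | target

Total step count: 11
Longest linear sequence: 9 steps (steps 1, 2, 3, 4, 6, 7, 8, 10 and 11, from farnesol 1 to target 18)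

Steps most likely to fail

1. Step 10. The cycloaddition may take another course: the nucleophilic diene terminus may add to the aldehyde carbonyl (aldol-type or hetero-Diels–Alder addition) in place of the triple bond, or the two partners may combine in the opposite orientation, so that ring A is not formed with the formyl group beside the phenol. The fallback sets out from 12 and comes back to the route at 18. Diene 12 would be combined with dimethyl but-2-ynedioate, a symmetrical dienophile without an aldehyde, under the conditions of step 10 to give dimethyl 3,5-dimethoxy-4-(TMS-chain-oxy)-3-(trimethylsilyloxy)cyclohexa-1,4-diene-1,2-dicarboxylate F1. The same dilute-acid work-up should aromatise and desilylate it to dimethyl 3-hydroxy-4-(HO-chain-oxy)-5-methoxyphthalate F2. LiOH in THF/H2O should then hydrolyse only the less hindered ester on C7a, since the ester on C3a is flanked by the phenoxide and the other carboxyl group, to give 3-hydroxy-4-(HO-chain-oxy)-5-methoxy-2-(methoxycarbonyl)benzoic acid F3. LiBH4 in THF reduces the remaining ester while the lithium carboxylate is left alone, giving 3-hydroxy-2-(hydroxymethyl)-4-(HO-chain-oxy)-5-methoxybenzoic acid F4, which should lactonise to 18 on acidification.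

2. Step 7. Methylation may take place at carbon in place of oxygen, or the allyloxy enolate may rearrange sigmatropically before it is alkylated. The fallback sets out from 10 and comes back to the route at 16; it moves the methylation to the end, where it is a phenol alkylation. Keto ester 10 would be silylated on oxygen with Me3SiCl and Et3N to methyl 2-(TMS-chain-oxy)-3-(trimethylsilyloxy)but-2-enoate F5. LiN(iPr)2 and Me3SiCl in THF at −78 °C should convert this into 1-methoxy-2-(TMS-chain-oxy)-1,3-bis(trimethylsilyloxy)buta-1,3-diene F6. Cycloaddition with 14 as in step 10 should give methyl 2-formyl-3-methoxy-4-(TMS-chain-oxy)-3,5-bis(trimethylsilyloxy)cyclohexa-1,4-diene-1-carboxylate F7, and the acidic work-up then methyl 2-formyl-3,5-dihydroxy-4-(HO-chain-oxy)benzoate F8. MeI (1.0 equiv) and K2CO3 in acetone should methylate only the 5-hydroxyl group, which is para to the formyl group and not hydrogen-bonded, while the 3-hydroxyl group is held in a hydrogen bond to the aldehyde; this gives 16.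

3. Step 6. The enol generated by the insertion may undergo a 3,3-sigmatropic shift of the allyl group to carbon, or the carbenoid may add to one of the alkenes, so that the ether is not obtained. The fallback sets out from 7 and comes back to the route at 10; it forms the ether bond by Williamson alkylation and adds the acetyl carbon afterwards. Alcohol 7 would be deprotonated with NaH in THF at 0 °C and alkylated with methyl bromoacetate to methyl 2-(TMS-chain-oxy)acetate F9. Its lithium enolate (LiN(iPr)2, THF, −78 °C) should add to acetaldehyde at −78 °C, below the temperature of Wittig rearrangement, to give methyl 3-hydroxy-2-(TMS-chain-oxy)butanoate F10 as a mixture of diastereomers. Dess–Martin periodinane with NaHCO3 in CH2Cl2 should oxidise this to 10.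

Further compounds
F1 | step 10 | dimethyl 3,5-dimethoxy-4-(TMS-chain-oxy)-3-(trimethylsilyloxy)cyclohexa-1,4-diene-1,2-dicarboxylate | COC(=O)C1=C(C(=O)OC)C(OC)(O[Si](C)(C)C)C(OC/C=C(\C)CC/C=C(\C)CCCC(C)(C)O[Si](C)(C)C)=C(OC)C1
F2 | step 10 | dimethyl 3-hydroxy-4-(HO-chain-oxy)-5-methoxyphthalate | COC(=O)c1cc(OC)c(OC/C=C(\C)CC/C=C(\C)CCCC(C)(C)O)c(O)c1C(=O)OC
F3 | step 10 | 3-hydroxy-4-(HO-chain-oxy)-5-methoxy-2-(methoxycarbonyl)benzoic acid | OC(=O)c1cc(OC)c(OC/C=C(\C)CC/C=C(\C)CCCC(C)(C)O)c(O)c1C(=O)OC
F4 | step 10 | 3-hydroxy-2-(hydroxymethyl)-4-(HO-chain-oxy)-5-methoxybenzoic acid | OC(=O)c1cc(OC)c(OC/C=C(\C)CC/C=C(\C)CCCC(C)(C)O)c(O)c1CO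
F5 | step 7 | methyl 2-(TMS-chain-oxy)-3-(trimethylsilyloxy)but-2-enoate | COC(=O)/C(OC/C=C(\C)CC/C=C(\C)CCCC(C)(C)O[Si](C)(C)C)=C(\C)O[Si](C)(C)C
F6 | step 7 | 1-methoxy-2-(TMS-chain-oxy)-1,3-bis(trimethylsilyloxy)buta-1,3-diene | C=C(O[Si](C)(C)C)/C(OC/C=C(\C)CC/C=C(\C)CCCC(C)(C)O[Si](C)(C)C)=C(/OC)O[Si](C)(C)C
F7 | step 7 | methyl 2-formyl-3-methoxy-4-(TMS-chain-oxy)-3,5-bis(trimethylsilyloxy)cyclohexa-1,4-diene-1-carboxylate | COC(=O)C1=C(C=O)C(OC)(O[Si](C)(C)C)C(OC/C=C(\C)CC/C=C(\C)CCCC(C)(C)O[Si](C)(C)C)=C(O[Si](C)(C)C)C1
F8 | step 7 | methyl 2-formyl-3,5-dihydroxy-4-(HO-chain-oxy)benzoate | COC(=O)c1cc(O)c(OC/C=C(\C)CC/C=C(\C)CCCC(C)(C)O)c(O)c1C=O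
F9 | step 6 | methyl 2-(TMS-chain-oxy)acetate | COC(=O)COC/C=C(\C)CC/C=C(\C)CCCC(C)(C)O[Si](C)(C)C
F10 | step 6 | methyl 3-hydroxy-2-(TMS-chain-oxy)butanoate | COC(=O)C(OC/C=C(\C)CC/C=C(\C)CCCC(C)(C)O[Si](C)(C)C)C(C)O
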